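**Plan**

- Retrosynthesis first removes the O-methyl group at the C2 oxygen, giving a 4-hydroxy-2-pyranone. The ring is then cut at C4–C5 and O1–C2.
- Ring atoms C2–C3(Et)–C4 map onto symmetrical ethylmalonic acid. O1–C6–C5(Me) are one specific enolate of an ethyl ketone that carries the side chain; this pairing is the feature that allows a one-flask [3+3] ring synthesis.
- The enolate is fixed as a triethylsilyl enol ether made by 1,4-hydrosilylation of a vinyl ketone. The vinyl ketone is cut at C11–C12 (alkylzinc acylation), and the chain at C3–C4 (epoxide opening by an 8-chlorooctyl Grignard reagent).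
- Forward order: the chain is joined first (epoxide opening, acetylation, Cl to I, zinc acylation, elimination, hydrosilylation), the single ring is closed in the annulation, and O-methylation ends the route.
- The only stereocentre comes from (S)-propylene oxide; no later step breaks a bond at that carbon.

Key step: step 8

**Route**

Step 1
Reactants: 1 1-bromo-8-chlorooctane; 2 (S)-propylene oxide
Product: 4 (S)-11-chloroundecan-2-ol, via 8-chlorooctylmagnesium bromide 3 (not isolated)
Conditions: Mg, THF, 40 °C; then CuI (5 mol%), 2, THF, −30 to 0 °C
Reagents that add atoms: none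
Why: Magnesium inserts selectively into the C–Br bond, and CuI-catalysed SN2 opening of the epoxide by the Grignard reagent occurs at the unsubstituted carbon, so the (S) carbinol centre is carried over unchanged from 2.

Step 2
Reactants: 4 (S)-11-chloroundecan-2-ol
Product: 5 (S)-11-chloroundecan-2-yl acetate
Conditions: Ac2O, pyridine, DMAP (cat.), CH2Cl2, rt
Reagents that add atoms: acetic anhydride, CC(=O)OC(C)=O
Why: DMAP-catalysed acetylation of a secondary alcohol acylates at oxygen without breaking the C–O bond of the stereocentre, so the configuration is retained.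

Step 3
Reactants: 5 (S)-11-chloroundecan-2-yl acetate
Product: 6 (S)-11-iodoundecan-2-yl acetate
Conditions: NaI (3 equiv), 2-butanone, 80 °C
Reagents that add atoms: sodium iodide, [Na+].[I-]
Why: Finkelstein exchange at an unhindered primary chloride is driven by precipitation of the chloride salt and leaves the secondary acetate untouched.

Step 4
Reactants: 6 (S)-11-iodoundecan-2-yl acetate; 7 3-chloropropionyl chloride
Product: 9 (S)-14-chloro-12-oxotetradecan-2-yl acetate, via (S)-(10-acetoxyundecyl)zinc iodide 8 (not isolated)
Conditions: Zn dust (activated with BrCH2CH2Br and Me3SiCl, few mol%), THF, 40 °C; then 7, Pd(PPh3)4 (5 mol%), THF, 0 °C to rt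
Reagents that add atoms: none
Why: Direct zinc insertion into a primary alkyl iodide tolerates the ester, and Negishi acylation of the alkylzinc iodide by the acid chloride stops at the ketone because the organozinc does not add to ketones or displace the alkyl chloride.

Step 5
Reactants: 9 (S)-14-chloro-12-oxotetradecan-2-yl acetate
Product: 10 (S)-12-oxotetradec-13-en-2-yl acetate
Conditions: Et3N (1.5 equiv), CH2Cl2, 0 °C to rt (BHT trace)
Reagents that add atoms: none
Why: E1cB elimination of hydrogen chloride from a β-chloro ketone is fast with a tertiary amine and gives the vinyl ketone under conditions too mild to affect the acetate.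

Step 6
Reactants: 10 (S)-12-oxotetradec-13-en-2-yl acetate
Product: 11 (S,Z)-12-(triethylsilyloxy)tetradec-12-en-2-yl acetate
Conditions: Et3SiH (1.2 equiv), RhCl(PPh3)3 (1 mol%), THF, 50 °C
Reagents that add atoms: triethylsilane, CC[SiH](CC)CC
Why: Rhodium-catalysed 1,4-hydrosilylation of an enone by a monohydrosilane delivers hydride to the terminal carbon and silicon to oxygen through the s-cis conformer, so the enol double bond is placed only between C12 and C13 and the Z isomer is expected.

Step 7
Reactants: 12 ethylmalonic acid
Product: 13 ethylmalonyl dichloride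
Conditions: SOCl2 (neat, excess), 50 °C to reflux; distillation under reduced pressure
Reagents that add atoms: thionyl chloride, O=S(Cl)Cl
Why: Conversion of a malonic acid into its dichloride with thionyl chloride is a standard acid chloride formation, and distillation removes excess reagent.

Step 8
Reactants: 11 (S,Z)-12-(triethylsilyloxy)tetradec-12-en-2-yl acetate; 13 ethylmalonyl dichloride
Product: 15 (S)-11-(5-ethyl-4-hydroxy-3-methyl-6-oxo-6H-pyran-2-yl)undecan-2-yl acetate, via diketo acid chloride 14 (not isolated)
Conditions: 13 (1.2 equiv), Et2O, −78 °C to rt, no base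
Reagents that add atoms: none
Why: The nucleophilic enol carbon of 11 (C13) attacks one acyl chloride of 13 in an uncatalysed Mukaiyama-type C-acylation, the silyl group leaves as its chloride, and the future C4–C5 bond is formed in diketo acid chloride 14. The chain ketone, now part of a 1,3-dicarbonyl unit, enolises toward the methyl-bearing carbon and its oxygen acylates the remaining acid chloride to form O1–C2 in a 6-exo-trig closure, after which tautomerisation gives the 4-hydroxy-2-pyranone. The closest known reaction type is the condensation of ketone silyl enol ethers with malonyl dichlorides, or of ketones with chlorocarbonyl ketenes, to 4-hydroxy-2-pyranones. No stereocentre is created, and the remote (S) acetate centre takes no part. The selectivity required is regiochemical, between the two α-carbons of the ketone, and it is secured by the position of the enol double bond set in step 6; because 13 is symmetrical, either acyl chloride may react first with the same result. Low temperature and the absence of base should keep the enol silane from equilibrating before the carbon–carbon bond is made.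

Step 9
Reactants: 15 (S)-11-(5-ethyl-4-hydroxy-3-methyl-6-oxo-6H-pyran-2-yl)undecan-2-yl acetate
Product: 16 (S)-11-(5-ethyl-6-methoxy-3-methyl-4-oxo-4H-pyran-2-yl)undecan-2-yl acetate (target)
Conditions: MeOTf (1.5 equiv), CH2Cl2, 0 °C to rt
Reagents that add atoms: methyl trifluoromethanesulfonate, COS(=O)(=O)C(F)(F)F
Why: Base-free O-alkylation of the neutral vinylogous acid by a hard methylating agent takes place at the lactone carbonyl oxygen, and loss of the hydroxyl proton then gives the 2-methoxy-4-pyranone, the established outcome for 3,5-dialkyl-4-hydroxy-2-pyranones.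

**Compound list**

1 | 1-bromo-8-chlorooctane | ClCCCCCCCCBr | starting material
2 | (S)-propylene oxide | C[C@H]1CO1 | starting material
3 | 8-chlorooctylmagnesium bromide | ClCCCCCCCC[Mg]Br | intermediate
4 | (S)-11-chloroundecan-2-ol | ClCCCCCCCCC[C@H](C)O | intermediate
5 | (S)-11-chloroundecan-2-yl acetate | ClCCCCCCCCC[C@H](C)OC(C)=O | intermediate
6 | (S)-11-iodoundecan-2-yl acetate | ICCCCCCCCC[C@H](C)OC(C)=O | intermediate
7 | 3-chloropropionyl chloride | ClCCC(=O)Cl | starting material
8 | (S)-(10-acetoxyundecyl)zinc iodide | I[Zn]CCCCCCCCC[C@H](C)OC(C)=O | intermediate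
9 | (S)-14-chloro-12-oxotetradecan-2-yl acetate | ClCCC(=O)CCCCCCCCC[C@H](C)OC(C)=O | intermediate
10 | (S)-12-oxotetradec-13-en-2-yl acetate | C=CC(=O)CCCCCCCCC[C@H](C)OC(C)=O | intermediate
11 | (S,Z)-12-(triethylsilyloxy)tetradec-12-en-2-yl acetate | C/C=C(\O[Si](CC)(CC)CC)CCCCCCCCC[C@H](C)OC(C)=O | intermediate
12 | ethylmalonic acid | CCC(C(=O)O)C(=O)O | starting material
13 | ethylmalonyl dichloride | CCC(C(=O)Cl)C(=O)Cl | intermediate
14 | (15S)-15-acetoxy-2-ethyl-4-methyl-3,5-dioxohexadecanoyl chloride (diketo acid chloride, mixture of epimers at C2 and C4) | CCC(C(=O)Cl)C(=O)C(C)C(=O)CCCCCCCCC[C@H](C)OC(C)=O | intermediate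
15 | (S)-11-(5-ethyl-4-hydroxy-3-methyl-6-oxo-6H-pyran-2-yl)undecan-2-yl acetate | CCC1=C(O)C(C)=C(CCCCCCCCC[C@H](C)OC(C)=O)OC1=O | intermediate
16 | (S)-11-(5-ethyl-6-methoxy-3-methyl-4-oxo-4H-pyran-2-yl)undecan-2-yl acetate | CCc1c(OC)oc(CCCCCCCCC[C@H](C)OC(C)=O)c(C)c1=O | target

**Step count**

Total steps: 9. Longest linear sequence: 8 steps (steps 1 to 6, then 8 and 9); step 7 is a one-step side branch.

**Steps most likely to fail**

Step 8. The hydrogen chloride formed in the ring closure may protodesilylate enol silane that has not yet reacted, and O-acylation or self-condensation of the dichloride may compete with C-acylation. The fallback sets out from 11, comes back at 15, and makes the two ring bonds in separate operations with a monofunctional acylating agent. Commercial diethyl ethylmalonate would be half-saponified (KOH, 1 equiv, EtOH, then acid) to 2-(ethoxycarbonyl)butanoic acid F1. Treatment with SOCl2 would give ethyl 2-(chlorocarbonyl)butanoate F2. ZnCl2-promoted C-acylation of 11 with F2 in CH2Cl2/Et2O should form the C4–C5 bond and give ethyl (15S)-15-acetoxy-2-ethyl-4-methyl-3,5-dioxohexadecanoate F3, with no strong acid in the flask. DBU in toluene at 60 °C would then lactonise F3 through the enol oxygen to give 15.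

Step 9. Methylation may take place in part at the C4 oxygen if some substrate reacts as its anion or as the minor tautomer, which would lower the regioselectivity. The fallback sets out from 15, comes back at 16, and blocks the competing oxygen before methylation. Silylation (TBSCl, imidazole, CH2Cl2) should give (S)-11-(4-(tert-butyldimethylsilyloxy)-5-ethyl-3-methyl-6-oxo-6H-pyran-2-yl)undecan-2-yl acetate F4, in which only the lactone carbonyl oxygen remains free. MeOTf in CH2Cl2 would convert F4 into (S)-2-(10-acetoxyundecyl)-4-(tert-butyldimethylsilyloxy)-5-ethyl-6-methoxy-3-methylpyrylium trifluoromethanesulfonate F5, the type of salt formed when 4-alkoxy-2-pyranones are O-methylated. Aqueous NaHCO3 should remove the silyl group from F5 and release 16.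

Step 4. Zinc insertion may be slow or incomplete, Wurtz-type homocoupling may consume the iodide, and premature loss of hydrogen chloride from the β-chloro ketone may lead to polymerisation during the coupling. The fallback sets out from 4, comes back at 10, and replaces steps 2 to 5; it forms the C11–C12 bond by Grignard addition to an aldehyde. Alcohol 4 would be deprotonated with i-PrMgCl, and the alkyl chloride converted with Mg in refluxing THF into chloromagnesium (S)-11-(chloromagnesio)undecan-2-olate F6, a Normant-type reagent. Addition of F6 to acrolein at −78 °C should give (2S)-tetradec-13-ene-2,12-diol F7 as a mixture of C12 epimers. MnO2 in CH2Cl2 would oxidise only the allylic alcohol, giving (S)-13-hydroxytetradec-1-en-3-one F8. Acetylation of F8 (Ac2O, pyridine, 0 °C) would then give 10.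

**Further compounds**

F1 | step 8 | 2-(ethoxycarbonyl)butanoic acid | CCOC(=O)C(CC)C(=O)O
F2 | step 8 | ethyl 2-(chlorocarbonyl)butanoate | CCOC(=O)C(CC)C(=O)Cl
F3 | step 8 | ethyl (15S)-15-acetoxy-2-ethyl-4-methyl-3,5-dioxohexadecanoate | CCOC(=O)C(CC)C(=O)C(C)C(=O)CCCCCCCCC[C@H](C)OC(C)=O
F4 | step 9 | (S)-11-(4-(tert-butyldimethylsilyloxy)-5-ethyl-3-methyl-6-oxo-6H-pyran-2-yl)undecan-2-yl acetate | CCC1=C(O[Si](C)(C)C(C)(C)C)C(C)=C(CCCCCCCCC[C@H](C)OC(C)=O)OC1=O
F5 | step 9 | (S)-2-(10-acetoxyundecyl)-4-(tert-butyldimethylsilyloxy)-5-ethyl-6-methoxy-3-methylpyrylium trifluoromethanesulfonate | CCc1c(OC)[o+]c(CCCCCCCCC[C@H](C)OC(C)=O)c(C)c1O[Si](C)(C)C(C)(C)C.[O-]S(=O)(=O)C(F)(F)F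
F6 | step 4 | chloromagnesium (S)-11-(chloromagnesio)undecan-2-olate | Cl[Mg]CCCCCCCCC[C@H](C)O[Mg]Cl
F7 | step 4 | (2S)-tetradec-13-ene-2,12-diol | C=CC(O)CCCCCCCCC[C@H](C)O
F8 | step 4 | (S)-13-hydroxytetradec-1-en-3-one | C=CC(=O)CCCCCCCCC[C@H](C)O
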